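Take a ratio of two times, D = t/τ. Here t is how long you leave the flask, and τ is the time in which substrate at the new concentration half reacts with partner at equal equivalents. The question counts substrate as reacted once it has gone into another species, so you follow the loss of substrate and leave the lagging target out of the reckoning.

| flask | substrate | partner | remark | time |
|---|---|---|---|---|
| midnight | 0.34 M | 1 equiv | run made earlier |  |
| summer | 0.25 M | 1 equiv | run made earlier |  |
| Wednesday's | 0.50 M | 1.00 equiv |  | 30 min |
| Thursday's | 0.50 M | 2.00 equiv |  | 30 min |

- midnight (time / min: substrate / %, target / %): 1.00: 95.0, 0; 2.50: 90.0, 1.0; 5.00: 81.4, 1.7; 8.00: 75.7, 5.0; 10.0: 69.6, 5.4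
- summer (time / min: substrate / %, target / %): 0.833: 97.2, 1.1; 1.50: 94.2, 0.5; 3.00: 91.9, 2.0; 6.00: 84.8, 2.6; 10.0: 75.7, 4.7

(scatter of a reading: 1 percentage point)

- what was read earlier has a scatter of 1 percentage point, one standard deviation
- what has gone from substrate into another species counts as reacted, even if it can come back

- part of the substrate that has reacted at the end, Wednesday's
- part of the substrate that has reacted at the end, Thursday's
- what raising the equivalents of partner from its lowest to its highest value here does to the part of the substrate that has reacted (changes below 5 percentage points count as none) (it falls / no change / it rises)

If the loss is first order in substrate and in partner, equal charges leave a fraction f = 1/(1 + t/τ), with τ inversely proportional to the concentration. The midnight run keeps 69.6 % at 10.0 min, which read this way and scaled to 0.50 M gives τ = 15.6 min. The summer run, read the same way, gives 15.6 min, so the scaling stands on two separate runs. With 30 min, the ratio is D = 1.93.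

That is one end, equal charges. At the other end, a large excess of partner, that rate law makes the loss exponential in time, the pseudo-first-order case. Between them, at 2.00 equiv with substrate as the limiting reagent, the same rate law gives f = 1/(2e^D − 1). My reckoning, with no return of substrate, therefore gives 65.8 % reacted on Wednesday's and 92.1 % on Thursday's.

The forecast stands lower on both, at 64 % and 89 %, and its trend is: it rises. In its words: “Possible reversal shades both down a little”.

Wednesday's gives 65.4 % and Thursday's 88.9 %, and the trend is: it rises, by 24 percentage points.

    substrate + partner → intermediate + released group (k = 0.110 M⁻¹ min⁻¹)
    intermediate ⇌ target (K = 0.320, k = 0.0940 min⁻¹)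
    intermediate ⇌ isomer of the product (K = 95.0, k = 0.0310 min⁻¹)
    substrate + released group ⇌ idle adduct, settled at all times (K = 0.560 M⁻¹)

On Wednesday's, isomer of the product stands at 22.0 % at the end, yet the step forming it makes no difference to the part reacted. Now take the neighbouring flask, Wednesday's recipe at 0.85 M of substrate and the same time. There τ shrinks with the concentration, so D becomes 3.28 and the equal-charge form gives 76.6 %. That flask stands at 77.0 %.

The readings come from a simulation from invented constants, noise included.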